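**Plan**

1. Locants: C1 (lactone C=O), O2, C3 (quaternary, methyl), C3a, C4, C4a, C5–C8, C8a (OH), C9, C9a for rings B, C and the lactone; C10 (bears the piperidine, bonded to C3) and C11 (CH2, bonded to C4) complete cyclopentane ring A; piperidine N1', C2' (on C10), C6' (methyl).
2. Cuts: C8a–O (ene oxygenation of a C8a=C9 alkene); C3a–C9a and C4–C4a together (intramolecular Diels–Alder); ester C1–O2; C3–CH3; C11–C4 (ring A opened to a divinyl ketone); the C10=C11 methylene; C2'–C10 (N-acyliminium alkylation).
3. Forward: piperidine from the chiral pool → ring A as a cyclopentenone by closure of C11–C4 → methyl carbinol → dienoate ester → ring B and the lactone in one cycloaddition (ring C arrives with the cyclohexenyl dienoic acid) → C8a–OH.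
4. Enabling feature: the oxygen-bearing C3 of ring A lies between C10 and C3a, so at the ketone level C11=C10–C3(=O)–C3a=C4 is a cross-conjugated divinyl ketone whose two β-carbons are C11 and C4; silicon on C4 leaves the alkene at C3a=C4, which is then the dienophile for ring B.
5. Stereochemistry: C6' from (S)-2-methylpiperidine; C2' by axial attack on the N-acyliminium ion (2,6-cis); C10 by protonation after the electrocyclization (A(1,3) control, epimerizable); C3 by methyl addition anti to the C10 substituent; C3a, C4, C4a by the tether-directed exo cycloaddition; C8a by suprafacial ene oxygenation on the open face.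

Key step: step 6

Remark: compound 3 is carried as a mixture at its N,O-acetal carbon, which becomes planar in step 4.

**Step 1**
Reactants: 1 (2S)-2-methylpiperidine
Product: 2 1-[(2S)-2-methylpiperidin-1-yl]ethan-1-one
Conditions: Ac2O, Et3N, DMAP (cat.), CH2Cl2, 0 °C to rt
Reagents that add atoms: acetic anhydride, CC(=O)OC(C)=O
Why: N-Acetylation (nucleophilic acyl substitution) installs the amide of the target early and activates the ring for α-oxidation, with C6' untouched.

**Step 2**
Reactants: 2 1-[(2S)-2-methylpiperidin-1-yl]ethan-1-one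
Product: 3 1-[(2S)-6-methoxy-2-methylpiperidin-1-yl]ethan-1-one (both epimers at the acetal carbon)
Conditions: constant current (2.5 F/mol), graphite anode, stainless-steel cathode, Et4NOTs, MeOH, 10 °C, undivided cell
Reagents that add atoms: methanol, CO
Why: Shono anodic oxidation gives the N-acyliminium ion at the less substituted α-carbon (the future C2'), which methanol traps, so the methyl-bearing C6' keeps its configuration.

**Step 3**
Reactants: 4 (3E)-4-(trimethylsilyl)but-3-en-2-one
Product: 5 trimethyl{[(3E)-4-(trimethylsilyl)buta-1,3-dien-2-yl]oxy}silane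
Conditions: Me3SiOTf, Et3N, Et2O, 0 °C
Reagents that add atoms: trimethylsilyl trifluoromethanesulfonate, C[Si](C)(C)OS(=O)(=O)C(F)(F)F
Why: Silyl enol ether formation by soft enolization at the methyl group, the only enolisable position, gives the 2-silyloxydiene without touching the vinylsilane.

**Step 4**
Reactants: 3 1-[(2S)-6-methoxy-2-methylpiperidin-1-yl]ethan-1-one; 5 trimethyl{[(3E)-4-(trimethylsilyl)buta-1,3-dien-2-yl]oxy}silane
Product: 6 1-[(2S,6S)-2-methyl-6-[(3E)-2-oxo-4-(trimethylsilyl)but-3-en-1-yl]piperidin-1-yl]ethan-1-one (2,6-cis)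
Conditions: Me3SiOTf (0.2 equiv), CH2Cl2, −78 to −40 °C
Reagents that add atoms: none
Why: Mukaiyama–Mannich reaction (N-acyliminium amidoalkylation): Me3SiOTf ionises the N,O-acetal and the enol silane adds to C2' by axial attack on the half-chair iminium ion whose C6' methyl is pseudoaxial (A(1,3) strain with the N-acetyl group), the well-precedented course to 2,6-cis-N-acylpiperidines, which sets C2' as S.

**Step 5**
Reactants: 6 1-[(2S,6S)-2-methyl-6-[(3E)-2-oxo-4-(trimethylsilyl)but-3-en-1-yl]piperidin-1-yl]ethan-1-one
Product: 7 1-[(2S,6S)-2-methyl-6-[(4E)-3-oxo-5-(trimethylsilyl)penta-1,4-dien-2-yl]piperidin-1-yl]ethan-1-one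
Conditions: (CH2O)n, i-Pr2NH2+ CF3CO2− (1 equiv), CF3CO2H (0.1 equiv), THF, 60 °C
Reagents that add atoms: formaldehyde (as paraformaldehyde), C=O
Why: Direct α-methylenation (Mannich condensation, then β-elimination of the amine) at C10, the only enolisable carbon of the ketone, introduces C11 and completes the divinyl ketone.

**Step 6**
Reactants: 7 1-[(2S,6S)-2-methyl-6-[(4E)-3-oxo-5-(trimethylsilyl)penta-1,4-dien-2-yl]piperidin-1-yl]ethan-1-one
Product: 8 1-[(2S,6S)-2-methyl-6-[(1R)-2-oxocyclopent-3-en-1-yl]piperidin-1-yl]ethan-1-one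
Conditions: FeCl3 (2.2 equiv), CH2Cl2, −30 to 0 °C; then aq NaHCO3
Reagents that add atoms: none
Why: FeCl3 on the ketone oxygen turns the cross-conjugated dienone C11=C10–C3(=O)–C3a=C4 into a 3-oxidopentadienyl cation, which closes ring A by thermal conrotatory 4π-electrocyclization between its two β-carbons C11 and C4 (Nazarov cyclization; the closest known type is the FeCl3-promoted silicon-directed variant with β-silyl divinyl ketones). The closure is electrocyclic (all five ring atoms come from the pentadienyl cation; formally 5-endo, but pericyclic and thermally allowed) and leaves a 2-oxidocyclopentenyl cation. Because the C4–Si bond is β to the cationic C3a, loss of the silyl group puts the double bond at C3a=C4 only, which is the regioselectivity the route needs, since without silicon the more substituted C10=C11 enone would form. The only new stereocentre, C10, arises when the cross-conjugated iron dienolate is protonated on quench: with C2'–H eclipsing the C3–O bond to avoid A(1,3) strain, the proton should enter anti to the N-acetyl nitrogen and give (10R), and since C10 stays epimerizable in 8 the minor epimer can be re-equilibrated with Et3N and recycled. The second equivalent of FeCl3 binds the amide oxygen so that it cannot trap the oxyallyl cation, and the low temperature avoids protodesilylation of the vinylsilane before cyclization.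

**Step 7**
Reactants: 8 1-[(2S,6S)-2-methyl-6-[(1R)-2-oxocyclopent-3-en-1-yl]piperidin-1-yl]ethan-1-one
Product: 9 1-[(2S,6S)-2-[(1R,2R)-2-hydroxy-2-methylcyclopent-3-en-1-yl]-6-methylpiperidin-1-yl]ethan-1-one
Conditions: MeLi, CeCl3 (anhydrous), THF, −78 °C; then aq NH4Cl
Reagents that add atoms: methyllithium, C[Li]
Why: Organocerium 1,2-addition to the enone (non-basic, so C10 is not enolised and the amide is left alone): the methyl group should enter C3 anti to the bulky C10 piperidinyl substituent, which sets C3 as R with the hydroxyl cis to the piperidine.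

**Step 8**
Reactants: 10 cyclohex-1-ene-1-carbaldehyde; 11 malonic acid
Product: 12 (2E)-3-(cyclohex-1-en-1-yl)prop-2-enoic acid
Conditions: pyridine, piperidine (cat.), 90 °C
Reagents that add atoms: none
Why: Knoevenagel–Doebner condensation with decarboxylation gives the (E)-dienoic acid under thermodynamic control.

**Step 9**
Reactants: 12 (2E)-3-(cyclohex-1-en-1-yl)prop-2-enoic acid
Product: 13 (2E)-3-(cyclohex-1-en-1-yl)prop-2-enoyl chloride
Conditions: (COCl)2, DMF (cat.), CH2Cl2, 0 °C to rt; evaporate
Reagents that add atoms: oxalyl chloride, O=C(Cl)C(Cl)=O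
Why: Acid chloride formation through the chloroiminium (Vilsmeier-type) catalyst is mild enough to leave the diene intact.

**Step 10**
Reactants: 9 1-[(2S,6S)-2-[(1R,2R)-2-hydroxy-2-methylcyclopent-3-en-1-yl]-6-methylpiperidin-1-yl]ethan-1-one; 13 (2E)-3-(cyclohex-1-en-1-yl)prop-2-enoyl chloride
Product: 15 (1R,5R)-5-[(2S,6S)-1-acetyl-6-methylpiperidin-2-yl]-1-methylcyclopent-2-en-1-yl (2E)-3-(cyclohex-1-en-1-yl)prop-2-enoate, via lithium alkoxide 14 (not isolated)
Conditions: LiN(SiMe3)2 (1.05 equiv), THF, −78 °C; then 13, −78 to 0 °C
Reagents that add atoms: none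
Why: O-Acylation of the preformed lithium alkoxide by the acid chloride overcomes the hindrance of the tertiary allylic alcohol and touches no stereocentre.

**Step 11**
Reactants: 15 (1R,5R)-5-[(2S,6S)-1-acetyl-6-methylpiperidin-2-yl]-1-methylcyclopent-2-en-1-yl (2E)-3-(cyclohex-1-en-1-yl)prop-2-enoate
Product: 17 pentacyclic cis-fused lactone with the C8a=C9 double bond (C9a–H cis to C3a–H; all other centres as in the target), via trans-fused lactone cycloadduct 16 (not isolated)
Conditions: o-dichlorobenzene (0.01 M), BHT (cat.), 185 °C, sealed tube, base-washed glass; then DBU (0.2 equiv), rt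
Reagents that add atoms: none
Why: Intramolecular Diels–Alder reaction of the (E)-dienoate (diene C9a=C9–C8a=C4a) with the cyclopentene C3a=C4: the three-atom ester tether from C3 forces addition to the cyclopentene face that carries the C3 oxygen (setting C3a and C4 cis to it) and the exo transition state that keeps ring A away from the diene should place C4a–H trans to C4–H, after which DBU epimerises C9a by enolisation to the more stable cis-fused lactone, which puts C9a–H on the open face for step 12.

**Step 12**
Reactants: 17 pentacyclic cis-fused lactone with the C8a=C9 double bond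
Product: 19 CNP0529632.1 (3R,3aS,4S,4aS,8aS,10R,2'S,6'S in the locants of the plan), via C8a hydroperoxide 18 (not isolated)
Conditions: O2, hν (visible), 5,10,15,20-tetraphenylporphyrin (cat.), CH2Cl2, −20 °C; then PPh3, rt
Reagents that add atoms: dioxygen, O=O
Why: Schenck ene reaction: singlet oxygen should attack the C8a=C9 alkene on the face opposite to C3 and C11 (the other face is shielded by the pseudoaxial C3 of the cis-fused lactone), bond to C8a and abstract the pseudoaxial C9a–H of the same face, so the double bond moves into conjugation at C9=C9a and the C8a oxygen ends trans to C4a–H (8aS), and PPh3 reduces the hydroperoxide to the alcohol.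

**Compound list**

1 | (2S)-2-methylpiperidine | C[C@H]1CCCCN1 | starting material
2 | 1-[(2S)-2-methylpiperidin-1-yl]ethan-1-one | CC(=O)N1[C@@H](C)CCCC1 | intermediate
3 | 1-[(2S)-6-methoxy-2-methylpiperidin-1-yl]ethan-1-one (epimers at C6) | CC(=O)N1[C@@H](C)CCCC1OC | intermediate
4 | (3E)-4-(trimethylsilyl)but-3-en-2-one | CC(=O)/C=C/[Si](C)(C)C | starting material
5 | trimethyl{[(3E)-4-(trimethylsilyl)buta-1,3-dien-2-yl]oxy}silane | C=C(O[Si](C)(C)C)/C=C/[Si](C)(C)C | intermediate
6 | 1-[(2S,6S)-2-methyl-6-[(3E)-2-oxo-4-(trimethylsilyl)but-3-en-1-yl]piperidin-1-yl]ethan-1-one | CC(=O)N1[C@@H](C)CCC[C@H]1CC(=O)/C=C/[Si](C)(C)C | intermediate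
7 | 1-[(2S,6S)-2-methyl-6-[(4E)-3-oxo-5-(trimethylsilyl)penta-1,4-dien-2-yl]piperidin-1-yl]ethan-1-one | CC(=O)N1[C@@H](C)CCC[C@H]1C(=C)C(=O)/C=C/[Si](C)(C)C | intermediate
8 | 1-[(2S,6S)-2-methyl-6-[(1R)-2-oxocyclopent-3-en-1-yl]piperidin-1-yl]ethan-1-one | CC(=O)N1[C@@H](C)CCC[C@H]1[C@H]1CC=CC1=O | intermediate
9 | 1-[(2S,6S)-2-[(1R,2R)-2-hydroxy-2-methylcyclopent-3-en-1-yl]-6-methylpiperidin-1-yl]ethan-1-one | CC(=O)N1[C@@H](C)CCC[C@H]1[C@H]1CC=C[C@@]1(C)O | intermediate
10 | cyclohex-1-ene-1-carbaldehyde | O=CC1=CCCCC1 | starting material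
11 | malonic acid | OC(=O)CC(=O)O | starting material
12 | (2E)-3-(cyclohex-1-en-1-yl)prop-2-enoic acid | OC(=O)/C=C/C1=CCCCC1 | intermediate
13 | (2E)-3-(cyclohex-1-en-1-yl)prop-2-enoyl chloride | ClC(=O)/C=C/C1=CCCCC1 | intermediate
14 | lithium alkoxide of 9 | CC(=O)N1[C@@H](C)CCC[C@H]1[C@H]1CC=C[C@@]1(C)O[Li] | intermediate
15 | (1R,5R)-5-[(2S,6S)-1-acetyl-6-methylpiperidin-2-yl]-1-methylcyclopent-2-en-1-yl (2E)-3-(cyclohex-1-en-1-yl)prop-2-enoate | CC(=O)N1[C@@H](C)CCC[C@H]1[C@H]1CC=C[C@@]1(C)OC(=O)/C=C/C1=CCCCC1 | intermediate
16 | exo cycloadduct, trans-fused lactone (C9a–H trans to C3a–H), C8a=C9 alkene | CC(=O)N1[C@@H](C)CCC[C@H]1[C@H]1C[C@@H]2[C@H]3[C@H](C=C4CCCC[C@@H]24)C(=O)O[C@@]13C | intermediate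
17 | C9a epimer of 16, cis-fused lactone, C8a=C9 alkene | CC(=O)N1[C@@H](C)CCC[C@H]1[C@H]1C[C@@H]2[C@H]3[C@@H](C=C4CCCC[C@@H]24)C(=O)O[C@@]13C | intermediate
18 | C8a hydroperoxide with the C9=C9a double bond | CC(=O)N1[C@@H](C)CCC[C@H]1[C@H]1C[C@@H]2[C@H]3C(=C[C@]4(OO)CCCC[C@@H]24)C(=O)O[C@@]13C | intermediate
19 | CNP0529632.1 | CC(=O)N1[C@@H](C)CCC[C@H]1[C@H]1C[C@@H]2[C@H]3C(=C[C@]4(O)CCCC[C@@H]24)C(=O)O[C@@]13C | target

**Step count and risks**

Total steps: 12. Longest linear sequence: 9 steps (1, 2, 4, 5, 6, 7, 10, 11, 12).

Most likely to fail, first: step 11. The thermal cycloaddition onto an unactivated cyclopentene may be too slow, so that ionisation of the tertiary allylic ester (elimination or 1,3-acyloxy shift) takes over; the endo mode could also compete and erode the C4a configuration.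

Second: step 6. The oxyallyl cation may be captured by the amide oxygen, the cross-conjugated dienone 7 may polymerise before it cyclises, or the protonation at C10 may show poor facial selectivity. The fallback sets out from 3 and comes back at 8. Commercial cyclopent-2-en-1-one would be converted (LiN(i-Pr)2, Me3SiCl, THF, −78 °C) into trimethyl(cyclopenta-1,4-dien-1-yloxy)silane F1, used cold to avoid hydrogen shifts. Its Mukaiyama–Mannich reaction with the N-acyliminium ion from 3 (Me3SiOTf cat., CH2Cl2, −78 °C) would join C10 to C2' and give 8 directly, 2,6-cis by the same axial attack as in step 4. The C10 epimers would be equilibrated with Et3N and separated as in the main route.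

Third: step 12. Singlet oxygen may abstract hydrogen from C8 or C4a instead of C9a (wrong regiochemistry of the ene reaction), or approach the hindered face. The fallback sets out from 17 and comes back at 19. Epoxidation with dimethyldioxirane (acetone, 0 °C) on the same open face would give the 8a,9-epoxide F2. DBU (toluene, 60 °C) would then open it by E1cB elimination from the lactone enolate, which forms the C9=C9a double bond and leaves the C8a tertiary alcohol where the epoxide placed the oxygen.

**Further compounds**

F1 | step 6 | trimethyl(cyclopenta-1,4-dien-1-yloxy)silane | C[Si](C)(C)OC1=CCC=C1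
F2 | step 12 | 8a,9-epoxide of 17 (oxygen trans to C4a–H) | CC(=O)N1[C@@H](C)CCC[C@H]1[C@H]1C[C@@H]2[C@H]3[C@@H]([C@H]5O[C@]54CCCC[C@@H]24)C(=O)O[C@@]13C
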